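**Retrosynthetic overview**
- Aryl–furan bond last: Ir C–H borylation at furan C5 of ester 8, then Suzuki coupling with unprotected bromohydroquinone 9, so no phenol protection is needed.
- Ester 8 from (S)-alcohol 6 and senecioic acid 7 by O-acylation.
- Key C–C bond, C1–C2 of the side chain: the carbonyl carbon of 3-furaldehyde 3 is turned into a chiral α-silyloxy carbanion on copper and joined to the electrophilic CH2 of a π-prenyl-palladium made from carbonate 2. Both carbons are natively electrophilic, and the stereocentre is set in this step.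
- Rings: none are formed; the furan (3) and the arene (9) are bought.

Assumption: the SMILES encodes the (S)-carbinol (O > furyl > CH2 > H) and that enantiomer is made; NHC* is one antipode of a C2-symmetric chiral imidazolin-2-ylidene (as its CuCl complex), picked in a first run so that Mosher analysis of 6 shows (S); the SMILES of 4 omits this ligand and is written for stereoretentive carbon transfer from Cu via Pd.

**Step 1**
Reactants: 1 3-methylbut-2-en-1-ol (prenol)
Product: 2 tert-butyl (3-methylbut-2-en-1-yl) carbonate
Conditions: Boc2O, Bu4NHSO4 (cat.), 30% aq NaOH, CH2Cl2, 0 °C to rt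
Reagents that add atoms: di-tert-butyl dicarbonate, CC(C)(C)OC(=O)OC(=O)OC(C)(C)C
Why: Phase-transfer O-alkoxycarbonylation of the primary allylic alcohol gives the allylic carbonate without touching the alkene, and no stereocentre is formed.

**Step 2 (key step)**
Reactants: 3 furan-3-carbaldehyde; 2 tert-butyl (3-methylbut-2-en-1-yl) carbonate
Product: 6 (S)-1-(furan-3-yl)-4-methylpent-3-en-1-ol, via α-silyloxy(furan-3-yl)methylcopper(I)·NHC* 4 (not isolated), via (S)-O-dimethylphenylsilyl ether 5 (not isolated)
Conditions: PhMe2Si–Bpin (1.5 equiv), (NHC*)CuCl (10 mol %), NaOtBu (10 mol %), Pd(dba)2/dppf (5 mol %), toluene, 25 °C; then MeOH, K2CO3 (cat.), rt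
Reagents that add atoms: (dimethylphenylsilyl)boronic acid pinacol ester, C[Si](C)(c1ccccc1)B1OC(C)(C)C(C)(C)O1 (its silyl group is carried in 4 and 5 only)
Why: Proposed new method: this extends the synergistic chiral NHC–Cu/Pd silylative coupling of aromatic aldehydes with aryl and allyl electrophiles to 3-furaldehyde and a prenyl carbonate, where Cu–Si adds across C=O, a [1,2]-Brook rearrangement gives the configurationally defined α-silyloxy organocopper 4 (a chiral α-alkoxy carbanion equivalent), and stereospecific Cu-to-Pd transmetalation and reductive elimination at the unhindered CH2 terminus of the Tsuji–Trost-type π-prenyl-Pd give linear 5; the (S) centre is set by NHC* in the enantiodetermining silyl-cupration of the aldehyde face, and the labile PhMe2Si ether is methanolysed in the same flask.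

**Step 3**
Reactants: 6 (S)-1-(furan-3-yl)-4-methylpent-3-en-1-ol; 7 3-methylbut-2-enoic acid (senecioic acid)
Product: 8 (S)-1-(furan-3-yl)-4-methylpent-3-en-1-yl 3-methylbut-2-enoate
Conditions: DCC, DMAP (cat.), CH2Cl2, 0 °C to rt
Reagents that add atoms: none
Why: Steglich esterification acylates the secondary alcohol on oxygen under near-neutral conditions, so the C–O bond at the stereocentre is not broken (configuration retained) and the senecioyl double bond is not deconjugated.

**Step 4**
Reactants: 8 (S)-1-(furan-3-yl)-4-methylpent-3-en-1-yl 3-methylbut-2-enoate; 9 2-bromobenzene-1,4-diol (bromohydroquinone)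
Product: 11 (S)-1-[5-(2,5-dihydroxyphenyl)furan-3-yl]-4-methylpent-3-en-1-yl 3-methylbut-2-enoate (CNP0293096.1), via furan-5-yl pinacol boronate 10 (not isolated)
Conditions: [Ir(OMe)(cod)]2 (1.5 mol %), dtbpy (3 mol %), B2pin2 (0.6 equiv), THF, 25 to 40 °C; then 9 (1.3 equiv), XPhos Pd G3 (3 mol %), degassed 0.5 M aq K3PO4, 40 °C; degassed aq NH4Cl/ascorbic acid work-up
Reagents that add atoms: bis(pinacolato)diboron, CC1(C)OB(OC1(C)C)B1OC(C)(C)C(C)(C)O1 (its boryl group is carried in 10 only)
Why: Sterically governed Ir-catalysed C–H borylation takes the only unhindered α-C–H of the 3-substituted furan (C5), and the 2-furyl boronate is consumed at once in a fast Suzuki–Miyaura coupling with a bulky biarylphosphine Pd catalyst at 40 °C, which tolerates free phenols and leaves the ester, both alkenes and the stereocentre untouched.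

**Compound list**
1 | 3-methylbut-2-en-1-ol (prenol) | CC(C)=CCO | starting material
2 | tert-butyl (3-methylbut-2-en-1-yl) carbonate | CC(C)=CCOC(=O)OC(C)(C)C | intermediate
3 | furan-3-carbaldehyde | O=Cc1ccoc1 | starting material
4 | (S)-[(dimethylphenylsilyl)oxy](furan-3-yl)methylcopper(I)·NHC* (ligand on Cu not drawn) | [Cu][C@H](O[Si](C)(C)c1ccccc1)c1ccoc1 | intermediate
5 | (S)-{[1-(furan-3-yl)-4-methylpent-3-en-1-yl]oxy}dimethyl(phenyl)silane | CC(C)=CC[C@H](O[Si](C)(C)c1ccccc1)c1ccoc1 | intermediate
6 | (S)-1-(furan-3-yl)-4-methylpent-3-en-1-ol | CC(C)=CC[C@H](O)c1ccoc1 | intermediate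
7 | 3-methylbut-2-enoic acid | CC(C)=CC(=O)O | starting material
8 | (S)-1-(furan-3-yl)-4-methylpent-3-en-1-yl 3-methylbut-2-enoate | CC(C)=CC[C@H](OC(=O)C=C(C)C)c1ccoc1 | intermediate
9 | 2-bromobenzene-1,4-diol | Oc1ccc(O)c(Br)c1 | starting material
10 | (S)-4-methyl-1-[5-(4,4,5,5-tetramethyl-1,3,2-dioxaborolan-2-yl)furan-3-yl]pent-3-en-1-yl 3-methylbut-2-enoate | CC(C)=CC[C@H](OC(=O)C=C(C)C)c1coc(B2OC(C)(C)C(C)(C)O2)c1 | intermediate
11 | (S)-1-[5-(2,5-dihydroxyphenyl)furan-3-yl]-4-methylpent-3-en-1-yl 3-methylbut-2-enoate | CC(C)=CC[C@H](OC(=O)C=C(C)C)c1coc(-c2cc(O)ccc2O)c1 | target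

**Step count**
Total steps: 4. Longest linear sequence: 4 (1 → 2 → 6 → 8 → 11), or 3 counted from 3-furaldehyde.

**Steps most likely to fail**

Step 2 is the riskiest. The Brook rearrangement may be slow on the electron-rich 3-furyl system, the prenyl unit may couple in part at its tertiary end, and the ee or the sense of induction may be unsatisfactory. The fallback sets out from 3 and returns at 6. Aldehyde 3 is condensed with propane-1,3-dithiol (BF3·OEt2, CH2Cl2, 0 °C) to 2-(furan-3-yl)-1,3-dithiane F1. F1 is deprotonated (n-BuLi, THF, −40 °C) and this acyl-anion equivalent is alkylated with prenyl bromide at the primary carbon to give 2-(furan-3-yl)-2-(3-methylbut-2-en-1-yl)-1,3-dithiane F2. Neutral unmasking (MeI, CaCO3, aq MeCN) gives 1-(furan-3-yl)-4-methylpent-3-en-1-one F3 without conjugating the alkene. Corey–Bakshi–Shibata reduction with (R)-Me-CBS and BH3·SMe2 (furyl as the large group) then gives (S)-6.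

Step 4 is next. The free hydroquinone may be oxidised or may poison the catalyst, and the 2-furyl boronate may protodeboronate before it couples. The fallback sets out from 9, uses 10 made from 8 as before, and returns at 11. Bromohydroquinone 9 is silylated (TBSCl, imidazole, DMF) to 2-bromo-1,4-bis(tert-butyldimethylsilyloxy)benzene F5. F5 is coupled with boronate 10 (XPhos Pd G3, K3PO4, THF/H2O, 40 °C) to the bis-TBS ether of the target F6. The phenolic silyl ethers are then removed with KHF2 in MeOH at rt, which leaves the ester alone, to give 11; any silyl loss during the coupling is harmless.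

Step 3 is the least risky of the three. Possible problems are N-acylurea formation, partial deconjugation to the 3-methylbut-3-enoate, or ionisation of the furylic ester on silica. The fallback sets out from 6 and returns at 8. Alcohol 6 is acylated with diethylphosphonoacetic acid (EDC, DMAP) to (S)-1-(furan-3-yl)-4-methylpent-3-en-1-yl 2-(diethoxyphosphoryl)acetate F4, which cannot deconjugate. A Horner–Wadsworth–Emmons reaction of F4 with acetone (NaH, THF, 0 °C to rt) then builds the senecioate double bond and gives 8.

**Further compounds**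
F1 | step 2 | 2-(furan-3-yl)-1,3-dithiane | C1CSC(SC1)c1ccoc1
F2 | step 2 | 2-(furan-3-yl)-2-(3-methylbut-2-en-1-yl)-1,3-dithiane | CC(C)=CCC1(SCCCS1)c1ccoc1
F3 | step 2 | 1-(furan-3-yl)-4-methylpent-3-en-1-one | CC(C)=CCC(=O)c1ccoc1
F4 | step 3 | (S)-1-(furan-3-yl)-4-methylpent-3-en-1-yl 2-(diethoxyphosphoryl)acetate | CC(C)=CC[C@H](OC(=O)CP(=O)(OCC)OCC)c1ccoc1
F5 | step 4 | 2-bromo-1,4-bis(tert-butyldimethylsilyloxy)benzene | CC(C)(C)[Si](C)(C)Oc1ccc(O[Si](C)(C)C(C)(C)C)c(Br)c1
F6 | step 4 | (S)-1-{5-[2,5-bis(tert-butyldimethylsilyloxy)phenyl]furan-3-yl}-4-methylpent-3-en-1-yl 3-methylbut-2-enoate | CC(C)=CC[C@H](OC(=O)C=C(C)C)c1coc(-c2cc(O[Si](C)(C)C(C)(C)C)ccc2O[Si](C)(C)C(C)(C)C)c1
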